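**Overview**

- **Cuts, outermost first:** the ArCH2–CH= bond and the =C–CH3 bond of the E alkene. Next, the O=C–CH2 bond on the alkene side of the chain ketone and the O=C–CH2 bond of the prenyl ketone. Last and together, the two bonds that tie the arms to the ring, C1–C(=O) and C2–CH2.
- **Enabling feature:** the chain O=C–C1(CH3)–C2(CH3)–CH2–C=O runs over the two neighbouring methyl-bearing quaternary carbons of the cyclopentane. Joining its first carbonyl carbon to its CH2 carbon in the aldol sense gives a cyclobutanol fused to the cyclopentane at C1–C2. That cyclobutanol is the [2+2] adduct of 1,2-dimethylcyclopentene (two equivalent alkene carbons) with the C5=C6 bond of a 1,3-dioxin-4-one.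
- **Forward order:** the five-membered ring is bought. The four-membered ring is closed by light and reopened by retro-aldol to an aldehyde ester. A temporary δ-lactone keeps the arms distinct while C1 gains allyl (then prenyl) and C2 gains propargyl. The arene comes last, then both carbinols become ketones and the hydroquinone is unmasked.
- **Stereochemistry:** both quaternary carbons (R,R, methyls cis) are set in the photocycloaddition, cis by the ring fusion and absolute by a (−)-menthone spiro acetal plus separation of diastereomers. The E alkene comes from syn-methylalumination and coupling with retention. All carbinol centres are uncontrolled and end as C=O.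

Key step: step 6

Assumption: the facial preference of an excited dioxinone cannot be derived safely from ground-state shielding, so the route is written for attack opposite the isopropyl-bearing carbon of the (6R) spiro epimer, and the assignment is checked at the adduct.

**Route**

Step 1
Reactants: 1 2-methylcyclopentanone (racemic)
Product: 2 1,2-dimethylcyclopentan-1-ol (racemic, diastereomer mixture)
Conditions: MeMgBr, Et2O, 0 °C to rt; aq. NH4Cl
Reagents that add atoms: methylmagnesium bromide, C[Mg]Br
Why: Grignard 1,2-addition to an unhindered cyclopentanone; the two stereocentres of 2 need no control because both are destroyed in step 2.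

Step 2
Reactants: 2 1,2-dimethylcyclopentan-1-ol
Product: 3 1,2-dimethylcyclopentene
Conditions: cat. TsOH·H2O, neat, 120 °C, product distilled out; fractional redistillation
Reagents that add atoms: none
Why: Acid-catalysed E1 dehydration under equilibrating conditions (Zaitsev control) should favour the tetrasubstituted ring alkene, and the trisubstituted and exocyclic isomers are cut off by fractional distillation.

Step 3
Reactants: 4 Meldrum's acid (2,2-dimethyl-1,3-dioxane-4,6-dione)
Product: 5 5-(methoxymethylene)-2,2-dimethyl-1,3-dioxane-4,6-dione
Conditions: HC(OMe)3 (excess, neat), reflux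
Reagents that add atoms: trimethyl orthoformate, COC(OC)OC
Why: Knoevenagel-type condensation of the acidic methylene with the orthoester, driven by loss of two molecules of methanol.

Step 4
Reactants: 5 5-(methoxymethylene)-2,2-dimethyl-1,3-dioxane-4,6-dione
Product: 6 5-(hydroxymethylene)-2,2-dimethyl-1,3-dioxane-4,6-dione (formyl Meldrum's acid)
Conditions: 2 M aq. HCl, rt
Reagents that add atoms: water, O
Why: Addition–elimination hydrolysis of a doubly activated enol ether, which should stop at the hydrogen-bonded hydroxymethylene tautomer.

Step 5
Reactants: 6 formyl Meldrum's acid; 7 (−)-menthone, (2S,5R)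
Product: 9 (6R,7S,10R)-7-isopropyl-10-methyl-1,5-dioxaspiro[5.5]undec-2-en-4-one, via formylketene 8 (not isolated)
Conditions: PhMe, reflux; SiO2 chromatography, then crystallisation
Reagents that add atoms: none
Why: Thermal cycloreversion of the acyl Meldrum's acid releases formylketene 8, which the ketone C=O traps in a hetero-Diels–Alder [4+2] reaction; C7 and C10 come unchanged from 7, the spiro carbon forms as both epimers, and the (6R) epimer is taken after separation.

Step 6
Reactants: 3 1,2-dimethylcyclopentene; 9 (6R,7S,10R)-spiro dioxinone
Product: 10 cis-anti-cis photoadduct, a (1R,5R,6R,7R)-1,5-dimethylbicyclo[3.2.0]heptane. Its C7–O and C6–C(=O)O are part of the 1,3-dioxan-4-one that still carries the spiro menthane (spiro carbon R). The methyl groups lie on the dioxanone side of the cyclobutane and the trimethylene bridge on the other side.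
Conditions: hν (medium-pressure Hg lamp, Pyrex, λ > 290 nm), 3 (10 equiv), EtOAc, −40 °C, Ar; excess 3 distilled back; SiO2 chromatography
Reagents that add atoms: none
Why: Enone–alkene [2+2] photocycloaddition, the first half of a de Mayo sequence: the triplet-excited dioxinone bonds to one carbon of the electron-rich alkene, and the resulting 1,4-biradical closes the second bond after spin inversion, so that C6 and C5 of the dioxinone end up attached to the two methyl-bearing carbons. The closest known reactions are the intermolecular photoadditions of 1,3-dioxin-4-ones, menthone spiro acetals among them, to cyclopentene and to tetrasubstituted alkenes such as 2,3-dimethylbut-2-ene. One ring is closed, the cyclobutane, by recombination of the 1,4-biradical; geometric constraint makes it cis-fused to both the five- and the six-membered ring, which places the two methyl groups cis. The two quaternary carbons (both R) are fixed by two elements acting together, the face of the dioxinone that is attacked (the one turned away from the isopropyl-bearing carbon of the spiro menthane) and the orientation of the alkene (trimethylene bridge pointing away from the dioxanone, cis-anti-cis); the two CH carbons of the cyclobutane follow from the same approach and lose their stereogenicity in step 7. Regioselectivity is not needed because the two alkene carbons are equivalent, and chemoselectivity over dioxinone dimerisation is secured by the large excess of alkene. Because the auxiliary is still attached, every adduct from the other face or the other orientation is a diastereomer that chromatography removes, and the structure of 10 is to be confirmed by X-ray analysis before it is carried on.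

Step 7
Reactants: 10 cis-anti-cis photoadduct
Product: 12 methyl 2-[(1R,2R)-2-formyl-1,2-dimethylcyclopentyl]acetate, via cyclobutanol ester 11 (not isolated)
Conditions: K2CO3 (0.2 equiv), MeOH, 0 °C
Reagents that add atoms: methanol, CO
Why: Methoxide opens the lactone (transesterification), the hemiketal left behind expels menthone, and the alkoxide of 11 breaks the former C5–C6 bond in a strain-driven retro-aldol reaction (second half of the de Mayo sequence); the quaternary carbons carry no acidic hydrogen and keep their configuration.

Step 8
Reactants: 12 methyl 2-[(1R,2R)-2-formyl-1,2-dimethylcyclopentyl]acetate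
Product: 14 (4aR,7aR)-1-allyl-4a,7a-dimethylhexahydrocyclopenta[c]pyran-3(1H)-one (C1 epimers), via hydroxy ester 13 (not isolated)
Conditions: allyl bromide, Zn dust, THF–sat. aq. NH4Cl, 0 °C to rt; then cat. TsOH, PhMe, 60 °C
Reagents that add atoms: allyl bromide, C=CCBr
Why: Zinc Barbier allylation is selective for the aldehyde over the ester, and δ-hydroxy ester 13, with both arms held cis on the ring, should lactonise readily under acid catalysis; the new carbinol carbon is left uncontrolled because it becomes a ketone in step 19.

Step 9
Reactants: 14 allyl lactone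
Product: 15 (4aR,7aR)-4a,7a-dimethyl-1-(3-methylbut-2-enyl)hexahydrocyclopenta[c]pyran-3(1H)-one (C1 epimers)
Conditions: 2-methyl-2-butene (large excess), second-generation Ru–NHC benzylidene catalyst (5 mol %), CH2Cl2, 40 °C, sealed vessel
Reagents that add atoms: 2-methyl-2-butene, CC=C(C)C
Why: Olefin cross-metathesis of a terminal alkene with excess 2-methyl-2-butene is the standard conversion of allyl into prenyl, and it avoids the γ-attack (reverse prenyl) that a prenyl metal would give at the aldehyde.

Step 10
Reactants: 15 prenyl lactone
Product: 16 (4aR,7aR)-4a,7a-dimethyl-1-(3-methylbut-2-enyl)octahydrocyclopenta[c]pyran-3-ol (lactol, epimers at C1 and C3)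
Conditions: DIBAL-H (1.1 equiv), CH2Cl2, −78 °C; aq. Rochelle salt
Reagents that add atoms: none
Why: Partial reduction of a lactone, in which the aluminium lactolate is stable at −78 °C and gives the lactol on work-up, while the alkene is inert.

Step 11
Reactants: 16 lactol
Product: 17 1-[(1R,2R)-2-(2-hydroxypent-4-ynyl)-1,2-dimethylcyclopentyl]-4-methylpent-3-en-1-ol (both carbinols as epimers)
Conditions: propargyl bromide, Zn dust (both in portions, excess), THF–sat. aq. NH4Cl, 0 °C to rt
Reagents that add atoms: propargyl bromide, C#CCBr
Why: Barbier propargylation, in which allenylzinc bromide adds by SE2′ to the hydroxy aldehyde in equilibrium with the lactol and should therefore give the homopropargylic alcohol; the new carbinol carbon again needs no control.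

Step 12
Reactants: 17 enyne diol
Product: 18 bis-TBS ether of 17, (1R,2R)-1-[1-(TBSO)-4-methylpent-3-enyl]-2-[2-(TBSO)pent-4-ynyl]-1,2-dimethylcyclopentane
Conditions: TBSOTf (3 equiv), 2,6-lutidine, CH2Cl2, 0 °C to rt
Reagents that add atoms: tert-butyldimethylsilyl triflate, CC(C)(C)[Si](C)(C)OS(=O)(=O)C(F)(F)F
Why: Silylation with a silyl triflate is reactive enough for the neopentylic carbinol, and masking the homopropargylic oxygen prevents alkoxide-directed E-to-Z isomerisation of the alkenylalane in step 17.

Step 13
Reactants: 19 4-methoxy-2-methylphenol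
Product: 21 2-hydroxy-5-methoxy-3-methylbenzaldehyde, via salicyl alcohol 20 (not isolated)
Conditions: MgCl2, Et3N, (CH2O)n, MeCN, reflux; aq. HCl
Reagents that add atoms: formaldehyde (as paraformaldehyde), C=O
Why: Casnati–Skattebøl ortho-formylation, in which the magnesium phenolate delivers formaldehyde to the only free ortho position and a second formaldehyde oxidises 20 by hydride transfer.

Step 14
Reactants: 21 2-hydroxy-5-methoxy-3-methylbenzaldehyde
Product: 22 2,5-dimethoxy-3-methylbenzaldehyde
Conditions: MeI, K2CO3, DMF, rt
Reagents that add atoms: iodomethane, CI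
Why: Williamson O-methylation of an acidic salicylaldehyde phenol.

Step 15
Reactants: 22 2,5-dimethoxy-3-methylbenzaldehyde
Product: 23 (2,5-dimethoxy-3-methylphenyl)methanol
Conditions: NaBH4, MeOH, 0 °C
Reagents that add atoms: none
Why: Borohydride reduction of an aromatic aldehyde.

Step 16
Reactants: 23 (2,5-dimethoxy-3-methylphenyl)methanol
Product: 24 1-(chloromethyl)-2,5-dimethoxy-3-methylbenzene
Conditions: SOCl2, CH2Cl2, 0 °C to rt; used without chromatography
Reagents that add atoms: thionyl chloride, O=S(Cl)Cl
Why: Chlorodehydroxylation of an electron-rich benzylic alcohol through its chlorosulfite.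

Step 17
Reactants: 18 bis-TBS enyne; 24 benzylic chloride
Product: 26 (1R,2R)-1-[1-(TBSO)-4-methylpent-3-enyl]-2-[(E)-2-(TBSO)-6-(2,5-dimethoxy-3-methylphenyl)-4-methylhex-4-enyl]-1,2-dimethylcyclopentane, via alkenylalane 25 (not isolated)
Conditions: Me3Al (2.5 equiv), Cp2ZrCl2 (0.3 equiv), CH2Cl2, 0 °C to rt; volatiles removed in vacuo; 24, Pd(PPh3)4 (5 mol %), THF, rt
Reagents that add atoms: trimethylaluminium, C[Al](C)C
Why: Negishi zirconium-catalysed carboalumination adds CH3 and Al syn across the terminal alkyne with CH3 on the internal carbon, and the Pd(0)-catalysed cross-coupling of 25 with the benzylic chloride goes with retention, which together fix the E alkene; excess Me3Al is stripped off first to prevent methyl transfer, and the prenyl alkene and silyl ethers are inert.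

Step 18
Reactants: 26 coupled bis-TBS ether
Product: 27 (E)-1-[(1R,2R)-2-(1-hydroxy-4-methylpent-3-enyl)-1,2-dimethylcyclopentyl]-6-(2,5-dimethoxy-3-methylphenyl)-4-methylhex-4-en-2-ol (carbinol epimers)
Conditions: TBAF (5 equiv), THF, rt to 50 °C
Reagents that add atoms: none
Why: Fluoride cleavage of both silyl ethers, with gentle warming for the neopentylic one, on a substrate that has no base-sensitive group at this stage.

Step 19
Reactants: 27 diol
Product: 28 (E)-6-(2,5-dimethoxy-3-methylphenyl)-1-[(1R,2R)-1,2-dimethyl-2-(4-methylpent-3-enoyl)cyclopentyl]-4-methylhex-4-en-2-one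
Conditions: Dess–Martin periodinane (3 equiv), NaHCO3 (10 equiv), CH2Cl2, 0 °C to rt; cold neutral work-up, short pad of deactivated SiO2
Reagents that add atoms: none
Why: Bicarbonate-buffered Dess–Martin oxidation converts homoallylic alcohols into β,γ-unsaturated ketones without moving the double bond and removes both uncontrolled carbinol centres, while the neutral handling avoids conjugation and aldol closure of the 1,5-diketone.

Step 20
Reactants: 28 diketone dimethyl ether
Product: 29 2-{(E)-6-[(1R,2R)-1,2-dimethyl-2-(4-methylpent-3-enoyl)cyclopentyl]-3-methyl-5-oxohex-2-enyl}-6-methyl-1,4-benzoquinone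
Conditions: (NH4)2Ce(NO3)6 (2.5 equiv), MeCN–H2O, 0 °C, short reaction time
Reagents that add atoms: water, O
Why: Cerium(IV) oxidative demethylation of a 1,4-dimethoxyarene, in which water supplies both quinone oxygens and two methanol molecules leave, is much faster than attack on isolated trisubstituted alkenes, and the short time at 0 °C limits acid exposure.

Step 21
Reactants: 29 quinone
Product: 30 (E)-6-(2,5-dihydroxy-3-methylphenyl)-1-[(1R,2R)-1,2-dimethyl-2-(4-methylpent-3-enoyl)cyclopentyl]-4-methylhex-4-en-2-one (CNP0294415.1)
Conditions: Na2S2O4 (excess), Et2O–H2O, rt, Ar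
Reagents that add atoms: none
Why: Dithionite reduction of a quinone to the hydroquinone in a neutral two-phase medium leaves ketones and alkenes alone and avoids the acid that would close a chroman onto the side-chain alkene.

**Compound list**

1 | 2-methylcyclopentanone | CC1CCCC1=O | starting material
2 | 1,2-dimethylcyclopentan-1-ol (stereoisomer mixture) | CC1CCCC1(C)O | intermediate
3 | 1,2-dimethylcyclopentene | CC1=C(C)CCC1 | intermediate
4 | Meldrum's acid | CC1(C)OC(=O)CC(=O)O1 | starting material
5 | 5-(methoxymethylene)-2,2-dimethyl-1,3-dioxane-4,6-dione | COC=C1C(=O)OC(C)(C)OC1=O | intermediate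
6 | 5-(hydroxymethylene)-2,2-dimethyl-1,3-dioxane-4,6-dione | OC=C1C(=O)OC(C)(C)OC1=O | intermediate
7 | (−)-menthone, (2S,5R) | C[C@@H]1CC[C@H](C(=O)C1)C(C)C | starting material
8 | formylketene | O=CC=C=O | intermediate
9 | (6R,7S,10R)-7-isopropyl-10-methyl-1,5-dioxaspiro[5.5]undec-2-en-4-one | C[C@@H]1CC[C@H]([C@]2(C1)OC=CC(=O)O2)C(C)C | intermediate
10 | cis-anti-cis photoadduct carrying the menthone acetal | C[C@@H]1CC[C@H]([C@]2(C1)O[C@H]3[C@]4(C)CCC[C@]4(C)[C@H]3C(=O)O2)C(C)C | intermediate
11 | methyl (1R,5R,6R,7R)-7-hydroxy-1,5-dimethylbicyclo[3.2.0]heptane-6-carboxylate | O[C@H]1[C@]2(C)CCC[C@]2(C)[C@H]1C(=O)OC | intermediate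
12 | methyl 2-[(1R,2R)-2-formyl-1,2-dimethylcyclopentyl]acetate | O=C[C@]1(C)CCC[C@]1(C)CC(=O)OC | intermediate
13 | methyl 2-[(1R,2R)-2-(1-hydroxybut-3-enyl)-1,2-dimethylcyclopentyl]acetate (carbinol epimers) | C=CCC(O)[C@]1(C)CCC[C@]1(C)CC(=O)OC | intermediate
14 | (4aR,7aR)-1-allyl-4a,7a-dimethylhexahydrocyclopenta[c]pyran-3(1H)-one (C1 epimers) | C=CCC2[C@]1(C)CCC[C@]1(C)CC(=O)O2 | intermediate
15 | (4aR,7aR)-4a,7a-dimethyl-1-(3-methylbut-2-enyl)hexahydrocyclopenta[c]pyran-3(1H)-one (C1 epimers) | CC(C)=CCC2[C@]1(C)CCC[C@]1(C)CC(=O)O2 | intermediate
16 | (4aR,7aR)-4a,7a-dimethyl-1-(3-methylbut-2-enyl)octahydrocyclopenta[c]pyran-3-ol (epimers) | CC(C)=CCC2[C@]1(C)CCC[C@]1(C)CC(O)O2 | intermediate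
17 | 1-[(1R,2R)-2-(2-hydroxypent-4-ynyl)-1,2-dimethylcyclopentyl]-4-methylpent-3-en-1-ol (carbinol epimers) | CC(C)=CCC(O)[C@]1(C)CCC[C@]1(C)CC(O)CC#C | intermediate
18 | bis-TBS ether of 17 | CC(C)=CCC(O[Si](C)(C)C(C)(C)C)[C@]1(C)CCC[C@]1(C)CC(CC#C)O[Si](C)(C)C(C)(C)C | intermediate
19 | 4-methoxy-2-methylphenol | COc1ccc(O)c(C)c1 | starting material
20 | 2-(hydroxymethyl)-4-methoxy-6-methylphenol | COc1cc(C)c(O)c(CO)c1 | intermediate
21 | 2-hydroxy-5-methoxy-3-methylbenzaldehyde | COc1cc(C)c(O)c(C=O)c1 | intermediate
22 | 2,5-dimethoxy-3-methylbenzaldehyde | COc1cc(C)c(OC)c(C=O)c1 | intermediate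
23 | (2,5-dimethoxy-3-methylphenyl)methanol | COc1cc(C)c(OC)c(CO)c1 | intermediate
24 | 1-(chloromethyl)-2,5-dimethoxy-3-methylbenzene | COc1cc(C)c(OC)c(CCl)c1 | intermediate
25 | (E)-alkenyl(dimethyl)alane from 18 | CC(C)=CCC(O[Si](C)(C)C(C)(C)C)[C@]1(C)CCC[C@]1(C)CC(C/C(C)=C/[Al](C)C)O[Si](C)(C)C(C)(C)C | intermediate
26 | coupled E alkene, bis-TBS ether, arene as dimethyl ether | CC(C)=CCC(O[Si](C)(C)C(C)(C)C)[C@]1(C)CCC[C@]1(C)CC(C/C(C)=C/Cc1cc(OC)cc(C)c1OC)O[Si](C)(C)C(C)(C)C | intermediate
27 | diol from 26 (carbinol epimers) | CC(C)=CCC(O)[C@]1(C)CCC[C@]1(C)CC(O)C/C(C)=C/Cc1cc(OC)cc(C)c1OC | intermediate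
28 | bis(β,γ-unsaturated) 1,5-diketone, hydroquinone dimethyl ether | CC(C)=CCC(=O)[C@]1(C)CCC[C@]1(C)CC(=O)C/C(C)=C/Cc1cc(OC)cc(C)c1OC | intermediate
29 | quinone diketone | CC(C)=CCC(=O)[C@]1(C)CCC[C@]1(C)CC(=O)C/C(C)=C/CC1=CC(=O)C=C(C)C1=O | intermediate
30 | CNP0294415.1 | CC(C)=CCC(=O)[C@]1(C)CCC[C@]1(C)CC(=O)C/C(C)=C/Cc1cc(O)cc(C)c1O | target

**Step count**

Total: 21 steps. Longest linear sequence: 15 steps (steps 3–12 and 17–21, from Meldrum's acid).

**Steps most likely to fail**

**Step 6** is the least secure.
- The excited dioxinone may discriminate poorly between its two faces.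
- The alkene may show little preference between its two orientations, because either way carbon substituents (two methyl groups or the trimethylene bridge) come to lie over the dioxanone.
- Hydrogen transfer within the 1,4-biradical may compete with ring closure.
- An error in face alone or in orientation alone leads into the enantiomeric series, so material is lost at the separation.

The fallback replaces auxiliary control by resolution and sets out from 6 and 3. Thermolysis of 6 in toluene containing acetone should give 2,2-dimethyl-1,3-dioxin-4-one F1. Irradiation of it with excess 3 gives the racemic photoadducts F2, whose two orientations now converge. K2CO3 in methanol turns them into the racemic aldehyde ester F3. Condensation with (1R,2R)-N,N′-dimethyl-1,2-diphenylethane-1,2-diamine over molecular sieves gives two diastereomeric aminals, and no new stereocentre arises because the diamine is C2-symmetric. Chromatography or crystallisation delivers the imidazolidine F4 of the (R,R) series. Dilute aqueous acid in a two-phase system then releases the aldehyde, and the route is rejoined at 12.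

**Step 20:** the acidic cerium(IV) medium may shift either β,γ double bond into conjugation, start aldol closure of the 1,5-diketone, or attack the trisubstituted alkenes. The fallback changes the order of events so that the oxidant acts before the sensitive ketones exist. It sets out from 27, which is treated with ceric ammonium nitrate at 0 °C to give the quinone diol F5. Buffered Dess–Martin oxidation of both carbinols, to which a quinone is inert, then leads back to the route at 29.

**Step 17:** carbometalation may be slow or incomplete on a chain flanked by bulky silyl ethers, the alane may be protonated before it couples, and methyl transfer or homocoupling may consume the benzylic chloride. The fallback separates the two events and reverses the polarity of the coupling. It sets out from 18, whose alane 25 is quenched with iodine to give the (E)-alkenyl iodide F6, which can be purified. Chloride 24 is converted with zinc dust and LiCl in THF into the benzylzinc chloride F7. A palladium-catalysed Negishi coupling of the two returns to the route at 26.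

**Further compounds**

F1 | step 6 | 2,2-dimethyl-1,3-dioxin-4-one | CC1(C)OC=CC(=O)O1
F2 | step 6 | racemic acetonide photoadducts, cis-anti-cis and cis-syn-cis mixture | CC1(C)OC2C(C(=O)O1)C1(C)CCCC21C
F3 | step 6 | racemic methyl 2-(cis-2-formyl-1,2-dimethylcyclopentyl)acetate | O=C[C@]1(C)CCC[C@]1(C)CC(=O)OC.O=C[C@@]1(C)CCC[C@@]1(C)CC(=O)OC
F4 | step 6 | methyl 2-{(1R,2R)-2-[(4R,5R)-1,3-dimethyl-4,5-diphenylimidazolidin-2-yl]-1,2-dimethylcyclopentyl}acetate | CN1[C@H](c2ccccc2)[C@H](N(C)C1[C@]3(C)CCC[C@]3(C)CC(=O)OC)c4ccccc4
F5 | step 20 | quinone diol (carbinol epimers) | CC(C)=CCC(O)[C@]1(C)CCC[C@]1(C)CC(O)C/C(C)=C/CC1=CC(=O)C=C(C)C1=O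
F6 | step 17 | (E)-alkenyl iodide, bis-TBS ether | CC(C)=CCC(O[Si](C)(C)C(C)(C)C)[C@]1(C)CCC[C@]1(C)CC(C/C(C)=C/I)O[Si](C)(C)C(C)(C)C
F7 | step 17 | (2,5-dimethoxy-3-methylbenzyl)zinc chloride | COc1cc(C)c(OC)c(C[Zn]Cl)c1
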